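**Plan**

- Retrosynthesis: after removal of four MOM ethers, ring C is opened at C3–C4, which turns the C4 ketone into a ring A aldehyde and C2–C3 into a 1,1-disubstituted aryl enol ether, O1–C2(=C3H2)–ring B. The enol ether is traced back to an aryl ester (C=CH2 from C=O), the ester O1–C2 bond to a ring A salicylaldehyde and a ring B benzoic acid, and the three aryl–prenyl bonds to prenyl bromide.
- Forward: the diprenylated ring A aldehyde (from 2,4,6-trihydroxybenzaldehyde) and the ring B acid (from resorcinol by two ortho-lithiations) are joined as an ester. The aldehyde is masked, the ester methylenated, the aldehyde freed, and ring C is closed last.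
- Enabling feature: C4 is a carbonyl flanked by the C3 methylene, and C2 carries both O1 and ring B. An aldehyde C4–H can therefore add across a C2=C3 enol ether, so ring C, the ketone and the C2–H stereocentre arise in one isomerisation at unchanged oxidation level.
- Stereochemistry: the single stereocentre (2S) comes from the chiral bisphosphine on rhodium in that hydroacylation; no chiral starting material is used, and the final deprotection avoids base so ring C is not reopened.

Key step: step 10

Remark (assumption): the sense of induction of the ligand in step 10 cannot be predicted with confidence for this substrate class. The ligand enantiomer is assumed to be the one that a first screen shows to deliver the (2S) product.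

**Step 1**
Reactants: 1 2,4,6-trihydroxybenzaldehyde; 2 prenyl bromide (1-bromo-3-methylbut-2-ene)
Product: 3 2,4,6-trihydroxy-3,5-bis(3-methylbut-2-en-1-yl)benzaldehyde
Conditions: 2 (2.2 equiv), 10% aq. KOH, 0 °C → rt
Reagents that add atoms: none
Why: Nuclear C-prenylation of the phloroglucinol polyphenolate (SN2 on the allylic bromide by the ring carbons of the ambident anion in water) should go to the only two unsubstituted ring carbons, with mono-C- and O-prenylated material as separable side products.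

**Step 2**
Reactants: 3 2,4,6-trihydroxy-3,5-bis(3-methylbut-2-en-1-yl)benzaldehyde
Product: 4 2-hydroxy-4,6-bis(methoxymethoxy)-3,5-bis(3-methylbut-2-en-1-yl)benzaldehyde
Conditions: MOMCl (2.2 equiv), i-Pr2NEt (3 equiv), CH2Cl2, 0 °C → rt
Reagents that add atoms: chloromethyl methyl ether (MOMCl), COCCl
Why: MOM protection (Williamson-type O-alkylation) should take the para phenol and one ortho phenol, while the last ortho OH, hydrogen-bonded to the formyl oxygen, stays free and thereby differentiates the two equivalent ortho oxygens.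

**Step 3**
Reactants: 5 resorcinol
Product: 6 1,3-bis(methoxymethoxy)benzene
Conditions: NaH (2.5 equiv), DMF, 0 °C; MOMCl (2.4 equiv), 0 °C → rt
Reagents that add atoms: chloromethyl methyl ether (MOMCl), COCCl
Why: Williamson O-alkylation of both phenoxides (MOM protection) installs the two ortho-directing groups needed for steps 4 and 5.

**Step 4**
Reactants: 6 1,3-bis(methoxymethoxy)benzene; 2 prenyl bromide
Product: 8 1,3-bis(methoxymethoxy)-2-(3-methylbut-2-en-1-yl)benzene, via aryllithium 7 (not isolated)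
Conditions: n-BuLi, THF, 0 °C → rt; CuBr·SMe2 (10 mol %), 2, −78 °C → rt
Reagents that add atoms: none
Why: Directed ortho-metalation occurs at C2 between the two OMOM groups, and copper-assisted SN2 allylation of the aryllithium with the primary allylic bromide should give the linear prenyl arene.

**Step 5**
Reactants: 8 1,3-bis(methoxymethoxy)-2-(3-methylbut-2-en-1-yl)benzene
Product: 10 2,4-bis(methoxymethoxy)-3-(3-methylbut-2-en-1-yl)benzoic acid, via aryllithium 9 (not isolated)
Conditions: n-BuLi, TMEDA, THF, −20 → 0 °C; CO2 (g), −78 °C → rt; 1 M HCl to pH 4, 0 °C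
Reagents that add atoms: carbon dioxide, O=C=O
Why: A second directed ortho-metalation at the ring position next to one OMOM group (the two such positions are equivalent) followed by carboxylation gives the benzoic acid, and brief cold acidification to pH 4 should leave the MOM ethers intact.

**Step 6**
Reactants: 4 2-hydroxy-4,6-bis(methoxymethoxy)-3,5-bis(3-methylbut-2-en-1-yl)benzaldehyde; 10 2,4-bis(methoxymethoxy)-3-(3-methylbut-2-en-1-yl)benzoic acid
Product: 11 2-formyl-3,5-bis(methoxymethoxy)-4,6-bis(3-methylbut-2-en-1-yl)phenyl 2,4-bis(methoxymethoxy)-3-(3-methylbut-2-en-1-yl)benzoate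
Conditions: EDC·HCl (1.5 equiv), DMAP (1.0 equiv), CH2Cl2, 0 °C → rt
Reagents that add atoms: none
Why: Steglich esterification: the chelated phenol is the only free hydroxyl of 4, and the acylpyridinium formed from 10 should acylate it despite the two ortho substituents.

**Step 7**
Reactants: 11 2-formyl-3,5-bis(methoxymethoxy)-4,6-bis(3-methylbut-2-en-1-yl)phenyl 2,4-bis(methoxymethoxy)-3-(3-methylbut-2-en-1-yl)benzoate
Product: 12 2-(dimethoxymethyl)-3,5-bis(methoxymethoxy)-4,6-bis(3-methylbut-2-en-1-yl)phenyl 2,4-bis(methoxymethoxy)-3-(3-methylbut-2-en-1-yl)benzoate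
Conditions: HC(OMe)3 (5 equiv), PPTS (5 mol %), MeOH, rt; Et3N quench
Reagents that add atoms: trimethyl orthoformate, COC(OC)OC
Why: Acid-catalysed acetalisation driven by the orthoformate masks the aldehyde for the methylenation, and PPTS is too weak to cleave MOM ethers, methanolyse the aryl ester or protonate the prenyl double bonds.

**Step 8**
Reactants: 12 2-(dimethoxymethyl)-3,5-bis(methoxymethoxy)-4,6-bis(3-methylbut-2-en-1-yl)phenyl 2,4-bis(methoxymethoxy)-3-(3-methylbut-2-en-1-yl)benzoate
Product: 13 2-(dimethoxymethyl)-1-({1-[2,4-bis(methoxymethoxy)-3-(3-methylbut-2-en-1-yl)phenyl]ethenyl}oxy)-3,5-bis(methoxymethoxy)-4,6-bis(3-methylbut-2-en-1-yl)benzene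
Conditions: Cp2TiMe2 (3 equiv), toluene, 70 °C, dark; basic work-up
Reagents that add atoms: dimethyltitanocene (Cp2TiMe2), [CH3-].[CH3-].[Ti+4].c1cc[cH-]c1.c1cc[cH-]c1
Why: Petasis methylenation: Cp2Ti=CH2 generated thermally adds to the ester carbonyl and cycloreverts to the aryl 1-arylvinyl ether, while the acetal, the MOM ethers and the trisubstituted alkenes are inert to this non-acidic reagent.

**Step 9**
Reactants: 13 2-(dimethoxymethyl)-1-({1-[2,4-bis(methoxymethoxy)-3-(3-methylbut-2-en-1-yl)phenyl]ethenyl}oxy)-3,5-bis(methoxymethoxy)-4,6-bis(3-methylbut-2-en-1-yl)benzene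
Product: 14 2-({1-[2,4-bis(methoxymethoxy)-3-(3-methylbut-2-en-1-yl)phenyl]ethenyl}oxy)-4,6-bis(methoxymethoxy)-3,5-bis(3-methylbut-2-en-1-yl)benzaldehyde
Conditions: PPTS (2 mol %), acetone–H2O (20:1), 0 °C, short contact; NaHCO3 quench
Reagents that add atoms: water, O
Why: Acetal hydrolysis by way of an oxocarbenium ion stabilised by three ring oxygens should be much faster than C-protonation of the aryl enol ether or cleavage of the MOM acetals, so a trace of weak acid at 0 °C is expected to free only the aldehyde.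

**Step 10**
Reactants: 14 2-({1-[2,4-bis(methoxymethoxy)-3-(3-methylbut-2-en-1-yl)phenyl]ethenyl}oxy)-4,6-bis(methoxymethoxy)-3,5-bis(3-methylbut-2-en-1-yl)benzaldehyde
Product: 15 (2S)-2-[2,4-bis(methoxymethoxy)-3-(3-methylbut-2-en-1-yl)phenyl]-5,7-bis(methoxymethoxy)-6,8-bis(3-methylbut-2-en-1-yl)-2,3-dihydro-4H-chromen-4-one
Conditions: [Rh(cod)Cl]2 (2.5 mol %), DTBM-SEGPHOS (5.5 mol %) of the appropriate hand for (2S)-15, NaB[3,5-(CF3)2C6H3]4 (5 mol %), degassed 1,4-dioxane, 60 °C
Reagents that add atoms: none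
Why: Proposed new method: the aldehyde C–H of 14 should add oxidatively to the cationic monovalent rhodium–bisphosphine complex, the tethered enol ether then inserts into the Rh–H bond with hydrogen going to the oxygen- and aryl-bearing carbon (future C2) and rhodium to the terminal CH2 (future C3), and C–C reductive elimination from the seven-membered acyl–alkyl rhodacycle forms the C3–C4 bond and releases the catalyst. The closest known reaction type is the rhodium–bisphosphine-catalysed enantioselective intramolecular hydroacylation of 1,1-disubstituted alkenes in ortho-alkenyl benzaldehydes, which gives 3-substituted indanones and tetralones; an aryl enol ether as the alkene is the untested element. Ring C closes in a 6-endo-trig mode with respect to the enol ether C=C, the acyl carbon bonding to the terminal alkene carbon. The only new stereocentre, C2, is created when the hydride is delivered to one face of the prochiral 1,1-disubstituted alkene, and the chiral bisphosphine on rhodium is the controlling element. The step needs 6-endo over 5-exo regioselectivity (secured because the alternative requires reductive elimination at a fully substituted carbon), chemoselectivity for the enol ether over the three prenyl double bonds (these trisubstituted alkenes bind weakly and cannot reach the acyl carbon in an unstrained ring), and insertion faster than decarbonylation (the ortho OMOM oxygen at C5 can act as a hemilabile donor that holds the acyl hydride).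

**Step 11**
Reactants: 15 (2S)-2-[2,4-bis(methoxymethoxy)-3-(3-methylbut-2-en-1-yl)phenyl]-5,7-bis(methoxymethoxy)-6,8-bis(3-methylbut-2-en-1-yl)-2,3-dihydro-4H-chromen-4-one
Product: 16 (2S)-2-[2,4-dihydroxy-3-(3-methylbut-2-en-1-yl)phenyl]-5,7-dihydroxy-6,8-bis(3-methylbut-2-en-1-yl)-2,3-dihydro-4H-chromen-4-one
Conditions: 3 M aq. HCl/MeOH (1:10), rt → 40 °C, monitored; NaHCO3 to pH 6
Reagents that add atoms: none
Why: Acid-catalysed methanolysis of the four aryl MOM acetals, a standard end-game for prenylated flavanones, avoids base (no retro-oxa-Michael opening at C2) and at this acidity and temperature should not add the phenols across the prenyl double bonds.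

**Compound list**

1 | 2,4,6-trihydroxybenzaldehyde | O=Cc1c(O)cc(O)cc1O | starting material
2 | prenyl bromide (1-bromo-3-methylbut-2-ene) | CC(C)=CCBr | starting material
3 | 2,4,6-trihydroxy-3,5-bis(3-methylbut-2-en-1-yl)benzaldehyde | O=Cc1c(O)c(CC=C(C)C)c(O)c(CC=C(C)C)c1O | intermediate
4 | 2-hydroxy-4,6-bis(methoxymethoxy)-3,5-bis(3-methylbut-2-en-1-yl)benzaldehyde | O=Cc1c(O)c(CC=C(C)C)c(OCOC)c(CC=C(C)C)c1OCOC | intermediate
5 | resorcinol | Oc1cccc(O)c1 | starting material
6 | 1,3-bis(methoxymethoxy)benzene | COCOc1cccc(OCOC)c1 | intermediate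
7 | [2,6-bis(methoxymethoxy)phenyl]lithium | [Li]c1c(OCOC)cccc1OCOC | intermediate
8 | 1,3-bis(methoxymethoxy)-2-(3-methylbut-2-en-1-yl)benzene | COCOc1cccc(OCOC)c1CC=C(C)C | intermediate
9 | [2,4-bis(methoxymethoxy)-3-(3-methylbut-2-en-1-yl)phenyl]lithium | [Li]c1ccc(OCOC)c(CC=C(C)C)c1OCOC | intermediate
10 | 2,4-bis(methoxymethoxy)-3-(3-methylbut-2-en-1-yl)benzoic acid | COCOc1ccc(C(=O)O)c(OCOC)c1CC=C(C)C | intermediate
11 | 2-formyl-3,5-bis(methoxymethoxy)-4,6-bis(3-methylbut-2-en-1-yl)phenyl 2,4-bis(methoxymethoxy)-3-(3-methylbut-2-en-1-yl)benzoate | O=Cc1c(OC(=O)c2ccc(OCOC)c(CC=C(C)C)c2OCOC)c(CC=C(C)C)c(OCOC)c(CC=C(C)C)c1OCOC | intermediate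
12 | 2-(dimethoxymethyl)-3,5-bis(methoxymethoxy)-4,6-bis(3-methylbut-2-en-1-yl)phenyl 2,4-bis(methoxymethoxy)-3-(3-methylbut-2-en-1-yl)benzoate | COC(OC)c1c(OC(=O)c2ccc(OCOC)c(CC=C(C)C)c2OCOC)c(CC=C(C)C)c(OCOC)c(CC=C(C)C)c1OCOC | intermediate
13 | 2-(dimethoxymethyl)-1-({1-[2,4-bis(methoxymethoxy)-3-(3-methylbut-2-en-1-yl)phenyl]ethenyl}oxy)-3,5-bis(methoxymethoxy)-4,6-bis(3-methylbut-2-en-1-yl)benzene | COC(OC)c1c(OC(=C)c2ccc(OCOC)c(CC=C(C)C)c2OCOC)c(CC=C(C)C)c(OCOC)c(CC=C(C)C)c1OCOC | intermediate
14 | 2-({1-[2,4-bis(methoxymethoxy)-3-(3-methylbut-2-en-1-yl)phenyl]ethenyl}oxy)-4,6-bis(methoxymethoxy)-3,5-bis(3-methylbut-2-en-1-yl)benzaldehyde | O=Cc1c(OC(=C)c2ccc(OCOC)c(CC=C(C)C)c2OCOC)c(CC=C(C)C)c(OCOC)c(CC=C(C)C)c1OCOC | intermediate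
15 | (2S)-2-[2,4-bis(methoxymethoxy)-3-(3-methylbut-2-en-1-yl)phenyl]-5,7-bis(methoxymethoxy)-6,8-bis(3-methylbut-2-en-1-yl)-2,3-dihydro-4H-chromen-4-one | COCOc1ccc([C@@H]2CC(=O)c3c(OCOC)c(CC=C(C)C)c(OCOC)c(CC=C(C)C)c3O2)c(OCOC)c1CC=C(C)C | intermediate
16 | (2S)-2-[2,4-dihydroxy-3-(3-methylbut-2-en-1-yl)phenyl]-5,7-dihydroxy-6,8-bis(3-methylbut-2-en-1-yl)-2,3-dihydro-4H-chromen-4-one | CC(C)=CCc1c(O)ccc([C@@H]2CC(=O)c3c(O)c(CC=C(C)C)c(O)c(CC=C(C)C)c3O2)c1O | target

**Step count and risks**

Total steps: 11. Longest linear sequence: 9 steps (steps 3 to 11, from resorcinol).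

**Risk 1, step 10 (Proposed new method).** The acyl rhodium hydride may lose CO before the hindered, electron-rich enol ether inserts, or the insertion may occur with poor facial selectivity. The fallback uses known chemistry and closes ring C at O1–C2 instead; it sets out from 4 and 8 and comes back at 15.
- 4 is treated with MeMgBr (THF, 0 °C) to give the racemic secondary alcohol 2-(1-hydroxyethyl)-3,5-bis(methoxymethoxy)-4,6-bis(3-methylbut-2-en-1-yl)phenol F1.
- MnO2 (CH2Cl2, rt) oxidises it to the acetophenone 1-[2-hydroxy-4,6-bis(methoxymethoxy)-3,5-bis(3-methylbut-2-en-1-yl)phenyl]ethan-1-one F2.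
- 8 is lithiated as in step 5 (aryllithium 9) and quenched with DMF to give 2,4-bis(methoxymethoxy)-3-(3-methylbut-2-en-1-yl)benzaldehyde F3.
- Claisen–Schmidt condensation of the two (KOH, EtOH/H2O, rt) should give the (E)-2'-hydroxychalcone F4.
- NaOAc in refluxing EtOH closes it by oxa-Michael addition to the racemic flavanone F5.
- Kinetic resolution by asymmetric transfer hydrogenation follows (RuCl(p-cymene)[(R,R)-TsDPEN] or its antipode, whichever reduces the (2R) ketone faster; HCO2H/Et3N, rt). It should convert the (2R) ketone into the cis-(2R,4R)-flavan-4-ol F6 and leave the (2S) ketone 15, separated by chromatography.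

**Risk 2, step 9.** C-protonation of the enol ether may compete with ionisation of the acetal, which would hydrolyse the vinyl ether to a ketone and a phenol. The fallback carries the aldehyde carbon as a silyl-protected benzylic alcohol so that no acid meets the enol ether; it sets out from 4 and comes back at 14.
- 4 is reduced (NaBH4, MeOH/THF, 0 °C) to the salicyl alcohol 2-(hydroxymethyl)-3,5-bis(methoxymethoxy)-4,6-bis(3-methylbut-2-en-1-yl)phenol F7.
- TBSCl/imidazole (DMF, 0 °C) silylates the primary hydroxyl to give the silyl ether F8.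
- Steglich esterification with 10 as in step 6 gives the ester F9.
- Petasis methylenation as in step 8 gives the enol ether F10.
- TBAF (THF, 0 °C) frees the benzylic alcohol F11.
- MnO2 (CH2Cl2, rt) oxidises it to 14.

**Risk 3, step 11.** Brønsted acid may add the freed ortho phenols across the prenyl double bonds (chroman formation) or induce opening and reclosure at C2 with loss of enantiopurity. The fallback replaces protic solvolysis by an aprotic protecting-group exchange; it sets out from 15 and comes back at 16.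
- 15 is treated with Me3SiOTf and 2,2'-bipyridyl (CH2Cl2, 0 °C → rt), which should exchange each aryl MOM ether for a trimethylsilyl ether under weakly basic conditions to give the tetrakis(trimethylsilyl) ether F12.
- The labile silyl ethers are then hydrolysed with water (THF/pH 7 buffer, rt) to give 16.

**Further compounds**

F1 | step 10 | 2-(1-hydroxyethyl)-3,5-bis(methoxymethoxy)-4,6-bis(3-methylbut-2-en-1-yl)phenol (racemic) | CC(O)c1c(O)c(CC=C(C)C)c(OCOC)c(CC=C(C)C)c1OCOC
F2 | step 10 | 1-[2-hydroxy-4,6-bis(methoxymethoxy)-3,5-bis(3-methylbut-2-en-1-yl)phenyl]ethan-1-one | CC(=O)c1c(O)c(CC=C(C)C)c(OCOC)c(CC=C(C)C)c1OCOC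
F3 | step 10 | 2,4-bis(methoxymethoxy)-3-(3-methylbut-2-en-1-yl)benzaldehyde | O=Cc1ccc(OCOC)c(CC=C(C)C)c1OCOC
F4 | step 10 | (E)-3-[2,4-bis(methoxymethoxy)-3-(3-methylbut-2-en-1-yl)phenyl]-1-[2-hydroxy-4,6-bis(methoxymethoxy)-3,5-bis(3-methylbut-2-en-1-yl)phenyl]prop-2-en-1-one | COCOc1ccc(/C=C/C(=O)c2c(O)c(CC=C(C)C)c(OCOC)c(CC=C(C)C)c2OCOC)c(OCOC)c1CC=C(C)C
F5 | step 10 | racemic 2-[2,4-bis(methoxymethoxy)-3-(3-methylbut-2-en-1-yl)phenyl]-5,7-bis(methoxymethoxy)-6,8-bis(3-methylbut-2-en-1-yl)-2,3-dihydro-4H-chromen-4-one | COCOc1ccc(C2CC(=O)c3c(OCOC)c(CC=C(C)C)c(OCOC)c(CC=C(C)C)c3O2)c(OCOC)c1CC=C(C)C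
F6 | step 10 | (2R,4R)-2-[2,4-bis(methoxymethoxy)-3-(3-methylbut-2-en-1-yl)phenyl]-5,7-bis(methoxymethoxy)-6,8-bis(3-methylbut-2-en-1-yl)-3,4-dihydro-2H-chromen-4-ol | COCOc1ccc([C@H]2C[C@@H](O)c3c(OCOC)c(CC=C(C)C)c(OCOC)c(CC=C(C)C)c3O2)c(OCOC)c1CC=C(C)C
F7 | step 9 | 2-(hydroxymethyl)-3,5-bis(methoxymethoxy)-4,6-bis(3-methylbut-2-en-1-yl)phenol | OCc1c(O)c(CC=C(C)C)c(OCOC)c(CC=C(C)C)c1OCOC
F8 | step 9 | 2-({[tert-butyl(dimethyl)silyl]oxy}methyl)-3,5-bis(methoxymethoxy)-4,6-bis(3-methylbut-2-en-1-yl)phenol | CC(C)(C)[Si](C)(C)OCc1c(O)c(CC=C(C)C)c(OCOC)c(CC=C(C)C)c1OCOC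
F9 | step 9 | 2-({[tert-butyl(dimethyl)silyl]oxy}methyl)-3,5-bis(methoxymethoxy)-4,6-bis(3-methylbut-2-en-1-yl)phenyl 2,4-bis(methoxymethoxy)-3-(3-methylbut-2-en-1-yl)benzoate | CC(C)(C)[Si](C)(C)OCc1c(OC(=O)c2ccc(OCOC)c(CC=C(C)C)c2OCOC)c(CC=C(C)C)c(OCOC)c(CC=C(C)C)c1OCOC
F10 | step 9 | tert-butyl{[2-({1-[2,4-bis(methoxymethoxy)-3-(3-methylbut-2-en-1-yl)phenyl]ethenyl}oxy)-4,6-bis(methoxymethoxy)-3,5-bis(3-methylbut-2-en-1-yl)phenyl]methoxy}dimethylsilane | CC(C)(C)[Si](C)(C)OCc1c(OC(=C)c2ccc(OCOC)c(CC=C(C)C)c2OCOC)c(CC=C(C)C)c(OCOC)c(CC=C(C)C)c1OCOC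
F11 | step 9 | [2-({1-[2,4-bis(methoxymethoxy)-3-(3-methylbut-2-en-1-yl)phenyl]ethenyl}oxy)-4,6-bis(methoxymethoxy)-3,5-bis(3-methylbut-2-en-1-yl)phenyl]methanol | OCc1c(OC(=C)c2ccc(OCOC)c(CC=C(C)C)c2OCOC)c(CC=C(C)C)c(OCOC)c(CC=C(C)C)c1OCOC
F12 | step 11 | (2S)-2-[3-(3-methylbut-2-en-1-yl)-2,4-bis(trimethylsilyloxy)phenyl]-6,8-bis(3-methylbut-2-en-1-yl)-5,7-bis(trimethylsilyloxy)-2,3-dihydro-4H-chromen-4-one | C[Si](C)(C)Oc1ccc([C@@H]2CC(=O)c3c(O[Si](C)(C)C)c(CC=C(C)C)c(O[Si](C)(C)C)c(CC=C(C)C)c3O2)c(O[Si](C)(C)C)c1CC=C(C)C
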